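**Plan**

- Retrosynthesis: the allyl ether on O-6 of the benzofuran is removed last. Ring B is then cut at C1'–C2' (aldol) and at C1'–C6' (Claisen acylation), so that C1' becomes the ester carbon of a 6-(allyloxy)benzofuran-2-carboxylate and C2'–C6' become a symmetrical β-diketone that already carries both prenyl groups and both ring oxygens.
- Enabling feature: ring B is a resorcinol with O on C3' and C5', H on C4', prenyl on C2' and C6' and the benzofuran C-2 on C1'. This is the pattern a 1,3,5-triketone gives when its terminal α-methylene carbon closes onto its aryl ketone carbon; since C2' and C6' are equivalent, one diketone supplies both flanks.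
- Forward: ring A is bought as 2,4-dihydroxybenzaldehyde and the furan ring closes in step 2. Pentane-2,4-dione is prenylated at one terminus (step 3) and then at the other (step 4), and dianion aroylation joins the two fragments to the triketone (step 5). Ring B closes and aromatises in step 6, and deallylation (step 7) gives mulberrofuran V.
- Stereochemistry: the target has no stereocentre and no stereogenic double bond; the sp3 centres of the triketone and of the cyclic aldol adduct are uncontrolled and vanish on aromatisation.

Key step: step 6

Remark: all β-diketones and triketones are drawn as keto forms although they exist largely as enols; the methine between two carbonyl groups of the triketone is configurationally labile, so no configuration is assigned.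

**Step 1**
Reactants: 1 2,4-dihydroxybenzaldehyde
Product: 2 4-(allyloxy)-2-hydroxybenzaldehyde
Conditions: allyl bromide (1.05 equiv), K2CO3 (1.0 equiv), acetone, rt
Reagents that add atoms: allyl bromide, C=CCBr
Why: Williamson ether synthesis in which the 4-OH (para to the formyl group, more acidic) is alkylated selectively, because the 2-OH is held in a hydrogen bond to the aldehyde and only one equivalent of mild base is used.

**Step 2**
Reactants: 2 4-(allyloxy)-2-hydroxybenzaldehyde; 3 methyl bromoacetate
Product: 6 methyl 6-(allyloxy)benzofuran-2-carboxylate, via aryloxyacetate 4 (not isolated), via cyclic aldol adduct 5 (not isolated)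
Conditions: K2CO3 (2.5 equiv), DMF, rt then 110 °C
Reagents that add atoms: none
Why: Williamson O-alkylation of the remaining phenol is followed in the same pot by intramolecular aldol condensation of the ester α-carbon onto the ortho formyl group and dehydration to the aromatic furan (Rap–Stoermer-type benzofuran synthesis from a salicylaldehyde and an α-halo ester); the aryl allyl ether should survive because aromatic Claisen rearrangement needs a much higher temperature.

**Step 3**
Reactants: 7 pentane-2,4-dione; 8 prenyl bromide
Product: 9 8-methylnon-7-ene-2,4-dione
Conditions: LiN(i-Pr)2 (2.1 equiv), THF, −78 to 0 °C; 8 (1.0 equiv), 0 °C; 1 M HCl, 0 °C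
Reagents that add atoms: none
Why: γ-Alkylation of the 1,3-dianion of a β-diketone, in which the terminal carbanion, by far the more nucleophilic of the two anionic sites, displaces bromide from the primary allylic halide by SN2 while the central enolate stays untouched.

**Step 4**
Reactants: 9 8-methylnon-7-ene-2,4-dione; 8 prenyl bromide
Product: 10 2,12-dimethyltrideca-2,11-diene-6,8-dione
Conditions: LiN(i-Pr)2 (2.1 equiv), THF, −78 to 0 °C; 8 (1.05 equiv), 0 °C; 1 M HCl, 0 °C
Reagents that add atoms: none
Why: Second γ-alkylation of a β-diketone dianion; once the central proton is removed, kinetic deprotonation by the hindered amide should take place at the free methyl group and not at the C-5 methylene, so the second prenyl unit goes to the other terminus and gives the symmetrical diketone.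

**Step 5**
Reactants: 10 2,12-dimethyltrideca-2,11-diene-6,8-dione; 6 methyl 6-(allyloxy)benzofuran-2-carboxylate
Product: 11 1-[6-(allyloxy)benzofuran-2-yl]-9-methyl-2-(3-methylbut-2-enyl)dec-8-ene-1,3,5-trione
Conditions: 10 (2.1 equiv), LiN(i-Pr)2 (4.3 equiv), THF, −78 to 0 °C; 6 (1.0 equiv), −78 to 0 °C; AcOH, −78 °C
Reagents that add atoms: none
Why: Claisen-type aroylation of a β-diketone dianion at its terminal α-carbon with a non-enolisable aryl ester, a standard route to 1,3,5-triketones; 10 is symmetrical so either terminus gives the same product, and the second equivalent of dianion takes up the acidic proton of the triketone so that the ester should be consumed fully.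

**Step 6**
Reactants: 11 1-[6-(allyloxy)benzofuran-2-yl]-9-methyl-2-(3-methylbut-2-enyl)dec-8-ene-1,3,5-trione
Product: 13 5-[6-(allyloxy)benzofuran-2-yl]-4,6-bis(3-methylbut-2-enyl)benzene-1,3-diol, via cyclic aldol adduct 12 (not isolated)
Conditions: KOH (2 M aq., 6 equiv), MeOH, degassed, 0.02 M, 25 to 50 °C; then 1 M HCl to pH 6, 0 °C
Reagents that add atoms: none
Why: In aqueous-methanolic KOH the triketone rests as its C-4 enolate (in part the C-2/C-4 dianion), which shields the carbonyl groups from hydroxide, and reversible deprotonation of the terminal C-6 methylene gives a dienolate whose C-6 adds to the benzofuran-2-yl ketone carbon C-1, making the C1'–C2' bond of ring B in 12; E1cB loss of water across C-1/C-2 and two enolisations then give the resorcinol irreversibly. The closest known reaction type is the base-mediated aldol cyclisation–aromatisation of 2,4,6-triketones to 5-substituted resorcinols (diacetylacetone to orcinol), the polyketide-type folding also seen with 3,5,7-triketo acids. Ring B closes in the 6-(enolendo)-exo-trig mode. No stereocentre has to be controlled, since the three sp3 centres of 12 are erased on aromatisation. The step needs C-aldol closure to outrun retro-Claisen cleavage, O-cyclisation to a 4-pyranone and intermolecular condensation: every other enolisable carbon of 11 could close only a four-membered ring, the basic medium shuts off the acid-catalysed pyranone pathway, the weakly coordinating potassium ion in a protic solvent leaves the C-3/C-5 enolate free to turn its oxygens outward in the W-shape that brings C-2 and C-6 together (a chelating cation would hold them apart), high dilution disfavours intermolecular reaction, and the allyl ether keeps the benzofuran oxygen un-ionised so that C-1 stays electrophilic.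

**Step 7**
Reactants: 13 5-[6-(allyloxy)benzofuran-2-yl]-4,6-bis(3-methylbut-2-enyl)benzene-1,3-diol
Product: 14 mulberrofuran V
Conditions: Pd(PPh3)4 (5 mol %), morpholine (5 equiv), THF, rt, argon
Reagents that add atoms: none
Why: Tsuji–Trost-type deallylation, in which zerovalent palladium ionises the aryl allyl ether to a π-allyl complex that morpholine captures, freeing the phenol under neutral conditions; the prenyl groups carry no leaving group and should stay inert, and the absence of acid excludes cyclisation of the ortho-prenylphenols to chromans.

**Compound list**

1 | 2,4-dihydroxybenzaldehyde | O=Cc1ccc(O)cc1O | starting material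
2 | 4-(allyloxy)-2-hydroxybenzaldehyde | O=Cc1ccc(OCC=C)cc1O | intermediate
3 | methyl bromoacetate | COC(=O)CBr | starting material
4 | methyl 2-[5-(allyloxy)-2-formylphenoxy]acetate | COC(=O)COc1cc(OCC=C)ccc1C=O | intermediate
5 | methyl 6-(allyloxy)-3-hydroxy-2,3-dihydrobenzofuran-2-carboxylate (racemic mixture of diastereomers) | COC(=O)C1Oc2cc(OCC=C)ccc2C1O | intermediate
6 | methyl 6-(allyloxy)benzofuran-2-carboxylate | COC(=O)c1cc2ccc(OCC=C)cc2o1 | intermediate
7 | pentane-2,4-dione (acetylacetone) | CC(=O)CC(C)=O | starting material
8 | 1-bromo-3-methylbut-2-ene (prenyl bromide) | CC(C)=CCBr | starting material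
9 | 8-methylnon-7-ene-2,4-dione | CC(=O)CC(=O)CCC=C(C)C | intermediate
10 | 2,12-dimethyltrideca-2,11-diene-6,8-dione | CC(C)=CCCC(=O)CC(=O)CCC=C(C)C | intermediate
11 | 1-[6-(allyloxy)benzofuran-2-yl]-9-methyl-2-(3-methylbut-2-enyl)dec-8-ene-1,3,5-trione (racemic, configurationally labile) | C=CCOc1ccc2cc(C(=O)C(CC=C(C)C)C(=O)CC(=O)CCC=C(C)C)oc2c1 | intermediate
12 | 5-[6-(allyloxy)benzofuran-2-yl]-5-hydroxy-4,6-bis(3-methylbut-2-enyl)cyclohexane-1,3-dione (mixture of diastereomers) | C=CCOc1ccc2cc(C3(O)C(CC=C(C)C)C(=O)CC(=O)C3CC=C(C)C)oc2c1 | intermediate
13 | 5-[6-(allyloxy)benzofuran-2-yl]-4,6-bis(3-methylbut-2-enyl)benzene-1,3-diol (6-O-allyl mulberrofuran V) | C=CCOc1ccc2cc(-c3c(CC=C(C)C)c(O)cc(O)c3CC=C(C)C)oc2c1 | intermediate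
14 | mulberrofuran V | CC(C)=CCc1c(O)cc(O)c(CC=C(C)C)c1-c1cc2ccc(O)cc2o1 | target

**Step count and risks**

Total steps: 7. Longest linear sequence: 5 steps (steps 1, 2, 5, 6, 7 from 2,4-dihydroxybenzaldehyde; equally steps 3, 4, 5, 6, 7 from pentane-2,4-dione).

Steps most likely to fail:

1. Step 6 (aldol aromatisation of ring B).
 - What may go wrong: hydroxide may cleave the 2-alkyl-1,3-diketone unit by retro-Claisen fragmentation faster than the singly activated terminal methylene is deprotonated and cyclises, or the substrate may rest as unreactive polyanions.
 - Fallback, from 11 back to 13: the nucleophilic carbon is given a second, traceless activating group. The trilithio trianion of 11 (LiN(i-Pr)2, 3.3 equiv, THF, −78 to 0 °C) is carboxylated with CO2 at its terminal C-6 carbanion to give 7-[6-(allyloxy)benzofuran-2-yl]-2,6-bis(3-methylbut-2-enyl)-3,5,7-trioxoheptanoic acid F1.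
 - In aqueous KHCO3 at room temperature the C-2 methine of F1, now activated by both the carboxylate and the C-3 ketone, should add to the aryl ketone carbon. This is the established aldol folding of 3,5,7-triketo acids, here without hydroxide, and gives the cyclic hydroxy acid 2-[6-(allyloxy)benzofuran-2-yl]-2-hydroxy-1,3-bis(3-methylbut-2-enyl)-4,6-dioxocyclohexane-1-carboxylic acid F2, which is not isolated.
 - Adjusting to pH 4–5 and warming to 40 °C should make the β-keto acid lose CO2 and water and aromatise to 13. The aldol at a substituted C-2 and the decarboxylative aromatisation are extrapolations from the unsubstituted triketo acid case.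

2. Step 5 (dianion aroylation).
 - What may go wrong: proton transfer from the product to unreacted dianion may stall the acylation, acylation may be diverted to the central carbon or to oxygen, or a second dianion may add to the new ketone.
 - Fallback, from 6 and 10 back to 11: the bond is made by aldol addition at the aldehyde oxidation level and the ketone is restored afterwards. Ester 6 is reduced with LiAlH4 (THF, 0 °C) to [6-(allyloxy)benzofuran-2-yl]methanol F3, which is oxidised with MnO2 (CH2Cl2, rt) to 6-(allyloxy)benzofuran-2-carbaldehyde F4.
 - The dilithio dianion of 10 (LiN(i-Pr)2, 2.1 equiv, THF, −78 °C) adds through its terminal carbon to F4 in 1:1 stoichiometry, since the alkoxide formed does not quench the dianion. This gives 1-[6-(allyloxy)benzofuran-2-yl]-1-hydroxy-9-methyl-2-(3-methylbut-2-enyl)dec-8-ene-3,5-dione F5 as a mixture of diastereomers.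
 - MnO2 oxidation of the heteroaryl carbinol of F5 then gives 11.

3. Step 4 (second terminal prenylation).
 - What may go wrong: the second deprotonation of 9 may partly take place at the C-5 methylene, or proton exchange between the anions may divert the alkylation to the central carbon or cause over-alkylation, leaving a mixture that is hard to separate.
 - Fallback, from 7 and 8 back to 10: the diketone is assembled by a mixed Claisen condensation in which each arm arrives complete. K2CO3 in refluxing ethanol alkylates 7 at C-3 with 8 to give 3-(3-methylbut-2-enyl)pentane-2,4-dione F6, which is not isolated; ethanolysis removes one acetyl group in the same pot (retro-Claisen deacetylation) and gives 6-methylhept-5-en-2-one F7.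
 - The sodium enolate of F7 (NaH, THF, reflux) is acylated at its methyl group by an excess of ethyl 5-methylhex-4-enoate F8, a purchased ester, to give 10 after acidic work-up.

**Further compounds**

F1 | step 6 | 7-[6-(allyloxy)benzofuran-2-yl]-2,6-bis(3-methylbut-2-enyl)-3,5,7-trioxoheptanoic acid | C=CCOc1ccc2cc(C(=O)C(CC=C(C)C)C(=O)CC(=O)C(CC=C(C)C)C(O)=O)oc2c1
F2 | step 6 | 2-[6-(allyloxy)benzofuran-2-yl]-2-hydroxy-1,3-bis(3-methylbut-2-enyl)-4,6-dioxocyclohexane-1-carboxylic acid (mixture of diastereomers) | C=CCOc1ccc2cc(C3(O)C(CC=C(C)C)C(=O)CC(=O)C3(CC=C(C)C)C(O)=O)oc2c1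
F3 | step 5 | [6-(allyloxy)benzofuran-2-yl]methanol | OCc1cc2ccc(OCC=C)cc2o1
F4 | step 5 | 6-(allyloxy)benzofuran-2-carbaldehyde | O=Cc1cc2ccc(OCC=C)cc2o1
F5 | step 5 | 1-[6-(allyloxy)benzofuran-2-yl]-1-hydroxy-9-methyl-2-(3-methylbut-2-enyl)dec-8-ene-3,5-dione (mixture of diastereomers) | C=CCOc1ccc2cc(C(O)C(CC=C(C)C)C(=O)CC(=O)CCC=C(C)C)oc2c1
F6 | step 4 | 3-(3-methylbut-2-enyl)pentane-2,4-dione | CC(=O)C(CC=C(C)C)C(C)=O
F7 | step 4 | 6-methylhept-5-en-2-one | CC(=O)CCC=C(C)C
F8 | step 4 | ethyl 5-methylhex-4-enoate (purchased) | CCOC(=O)CCC=C(C)C
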